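The red flask is the one asked about, followed so far up to 15.0 h; the amber run was made earlier.

| flask | solid substrate | partner | temperature | remark | time |
|---|---|---|---|---|---|
| red | 10 mM | 11 mM | 100 °C | the very flask that is asked about, followed so far |  |
| amber | 15 mM | 11 mM | 85 °C | run made earlier |  |
| flask | 10 mM | 11.0 mM | 100 °C |  | 20 h |

| run | time / h | target / % |
|---|---|---|
| red | 1.33 | 30.5 |
| red | 2.00 | 43.2 |
| red | 4.00 | 72.9 |
| red | 6.00 | 64.4 |
| red | 10.0 | 51.8 |
| red | 15.0 | 43.5 |
| amber | 0.500 | 6.9 |
| amber | 2.00 | 31.0 |
| amber | 3.00 | 44.9 |
| amber | 4.00 | 56.5 |
| amber | 6.00 | 66.8 |
| amber | 8.00 | 64.8 |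

(standard deviation of a reading: 0.5 percentage points)

- percent here means solid substrate units held: one side product counts as two
- what is said of target includes solid product
- solid substrate, solid product is a solid; its amount is given per volume of the solution
- additions bring no volume worth counting
- what may be going on: solid substrate <-> dissolved substrate; 2 dissolved substrate -> side product; solid product <-> target; target <-> isomer of the product; dissolved substrate + partner -> target
- at the start none of the solid substrate is in solution

- dawn: at 20 h raise the temperature by 15 K, then wait 6.0 h
- autumn: at 20 h add partner, 50.0 % of the amount charged, then wait 6.0 h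
- dusk: change nothing and wait 6.0 h more

- target, in percent of the solid substrate first charged, at 20 h
- what to do for the largest gain in target; "none" if nothing gains more than 2 percentage points (dawn / autumn / dusk / none)
- target present, in percent of the solid substrate first charged, after dawn
- target present, in percent of the solid substrate first charged, after dusk

I looked at rates first. Red gained on average 0.229 /h of the charge up to its first reading, and its readings fell after 4.00 h. From 6.00 h to 10.0 h target fell by 0.0315 /h, and from 10.0 h to 15.0 h by 0.0166 /h. So the fall slowed by a factor 0.527 between the midpoints of these spans, which is a rate constant of 0.142 /h. A fall that keeps slowing this way adds up to a finite sum, and I reckoned that red would level off at 35.3 %.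

The zero of my scale was the symmetric case: target and isomer equally stable and sharing the whole charge, so a ratio of 1 and target at half of the charge. Red stood below that at 15.0 h already. Taking what is not target for isomer, I defined the balance ratio, isomer over target once the fall has ended (an equilibrium constant read from readings), as 1.83 for red at 100 °C. The same slowing gave me 39.3 % at 20 h.

The forecast said 39.4 % now, 37 % after dusk and 34.5 % after dawn, and chose none: “No action gains anything”.

The flask gave 37.3 %, and 34.6 % after dusk. The best step was dawn, with 50.4 %, a gain of 13 percentage points.

    solid substrate ⇌ dissolved substrate, rate k1*(cs1 - [dissolved substrate]) while solid is left; crystals form when [dissolved substrate] > cs1 (solubility = 5.70 mM, k = 1.44 × 10⁻⁴ /s)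
    2 dissolved substrate → side product (k = 0.0409 /M/s, Ea = 57.0 kJ/mol)
    solid product ⇌ target, rate k3*(cs3 - [target]) while solid is left; crystals form when [target] > cs3 (solubility = 3.30 mM, k = 0.00977 /s)
    target ⇌ isomer of the product (K = 2.00, k = 7.48 × 10⁻⁵ /s, Ea = 115 kJ/mol, ΔH = −26.0 kJ/mol)
    dissolved substrate + partner → target (k = 0.419 /M/s, Ea = 52.0 kJ/mol)
    (constants at 100 °C)

The relaxation half-life of dissolved target and isomer by their interconversion alone, both ways together, 1.72 h, is short against the 20 h of the flask, and at that time the flask held 61.0 % isomer to 37.3 % target, solid product 4.33 % counted in it, a ratio of 1.64. At 200 h the flask's ratio is 2.00, with solid product at 0 %. The neighbour with 6.6 mM partner held 66.0 % as target and isomer together at 20.0 h, so the balance ratio gives it 23.3 % target, and it held 22.0 %.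

(Readings and results stem from a simulated flask on assumed constants, and the scatter is random.)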